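**Retrosynthetic overview**
- The 2α-OH comes last, by hydroxyl-directed reduction of a C2 ketone. Before that, both angelates go onto a C6,C10-diol, and the β-epoxide is delivered by the free 10β-allylic alcohol.
- The C8 methyl group and the C8=C9 bond come from a cycloheptanone (dehydrogenation, then conjugate methylation with re-oxidation). The C6 oxygen is carried as a C–Si bond.
- The five-membered ring is closed last, by an intramolecular aldol (C3 to C4) of a 1,4-diketone.
- The seven-membered ring comes from a one-carbon oxidative semipinacol ring expansion of a 1-(1-methylallenyl)cyclohexanol. C5 migrates from C10 to C1, which makes the C1–C5 bond and the quaternary C1.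
- The cyclohexane comes from cyclohexenone by enantioselective conjugate silylation/aldol with isobutyraldehyde, followed by but-2-ynyl addition.

**Convention and assumption:** atoms carry daucane numbers (C1 quaternary ring-fusion carbon, C2–C4 five-ring carbons, C5 ring-fusion CH, C6–C10 seven-ring carbons, C14 the methyl on C8). α is the face that carries the C1 methyl group and H5. The side-chain carbinol centre made in step 1 is a mixture and is erased in step 3.

Step 1
Reactants: 1 cyclohex-2-en-1-one; 2 2-methylpropanal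
Product: 4 (2S,3S)-3-[dimethyl(phenyl)silyl]-2-(1-hydroxy-2-methylpropyl)cyclohexan-1-one (mixture at the side-chain carbinol carbon), via pinacolboron enolate 3 (not isolated)
Conditions: PhMe2Si–Bpin (1.1 equiv), CuCl (1 mol %), chiral imidazolinium salt (1.1 mol %), NaOt-Bu (2.2 mol %), THF, −78 °C; then 2 (1.5 equiv), −78 → −20 °C; pH 7 buffer
Reagents that add atoms: (dimethylphenylsilyl)boronic acid pinacol ester, C[Si](C)(c1ccccc1)B1OC(C)(C)C(C)(C)O1
Why: Copper–NHC-catalysed enantioselective conjugate silyl addition sets C6, and the boron enolate then adds to the aldehyde anti to the bulky silyl group to set C5 trans to it (tandem conjugate addition–aldol).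

Step 2
Reactants: 4 (2S,3S)-3-[dimethyl(phenyl)silyl]-2-(1-hydroxy-2-methylpropyl)cyclohexan-1-one; 5 1-bromobut-2-yne
Product: 7 (1S,2S,3S)-1-(buta-2,3-dien-2-yl)-3-[dimethyl(phenyl)silyl]-2-(1-hydroxy-2-methylpropyl)cyclohexan-1-ol, via but-2-ynylzinc bromide 6 (not isolated)
Conditions: 5 (3 equiv), Zn dust, LiCl, THF, 0 °C → rt; aq NH4Cl
Reagents that add atoms: zinc, [Zn] (atoms only in 6)
Why: In this Barbier-type propargylation the but-2-ynylzinc reacts through a cyclic SE2′ transition state, so its γ-carbon bonds to C10 and gives the 1-methylallenyl carbinol, and equatorial attack anti to the bulky C5 side chain leaves the C10 hydroxyl axial and anti to H5.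

Step 3
Reactants: 7 (1S,2S,3S)-1-(buta-2,3-dien-2-yl)-3-[dimethyl(phenyl)silyl]-2-(1-hydroxy-2-methylpropyl)cyclohexan-1-ol
Product: 8 1-{(1R,2S,6S)-2-(buta-2,3-dien-2-yl)-6-[dimethyl(phenyl)silyl]-2-hydroxycyclohexyl}-2-methylpropan-1-one
Conditions: Dess–Martin periodinane (1.2 equiv), NaHCO3, CH2Cl2, 0 °C
Reagents that add atoms: none
Why: Dess–Martin oxidation touches only the secondary carbinol, spares the tertiary allenyl carbinol, the allene and the silane, and erases the undefined side-chain centre.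

Step 4
Reactants: 8 1-{(1R,2S,6S)-2-(buta-2,3-dien-2-yl)-6-[dimethyl(phenyl)silyl]-2-hydroxycyclohexyl}-2-methylpropan-1-one
Product: 10 (2S,3R,4S)-2-acetyl-4-[dimethyl(phenyl)silyl]-2-methyl-3-(2-methylpropanoyl)cycloheptan-1-one, via allene oxide 9 (not isolated)
Conditions: VO(acac)2 (5 mol %), t-BuOOH (1.1 equiv, decane), 4 Å MS, toluene, −20 → 0 °C
Reagents that add atoms: tert-butyl hydroperoxide, CC(C)(C)OO
Why: Proposed new method: hydroxyl-directed vanadium epoxidation of the proximal, more substituted allene π bond gives the 2-methyleneoxirane 9 on the face syn to the C10 hydroxyl, in the rotamer that puts the small C9 methylene next to the C1 methyl group (least A1,2 strain), so the C10–C5 σ bond lies antiperiplanar to the C1–O bond; the Lewis acidic pentavalent vanadium alkoxide then triggers a semipinacol 1,2-shift in which C5 migrates in preference to C9, because the equatorial C6–Si bond is antiperiplanar to the migrating bond (β-silicon hyperconjugation); C5 moves from C10 to C1 with inversion at C1 and retention at C5, the six-membered ring becomes seven-membered, C10 becomes a ketone and the oxirane oxygen ends as the enolate of the new acetyl group, which fixes the quaternary C1 with its methyl group cis to H5; the closest known reaction types are the tandem epoxidation–semipinacol rearrangement of tertiary allylic alcohols, the directed epoxidation of allenyl carbinols to allene oxides and the electrophile-induced ring expansion of 1-allenylcyclobutanols.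

Step 5
Reactants: 10 (2S,3R,4S)-2-acetyl-4-[dimethyl(phenyl)silyl]-2-methyl-3-(2-methylpropanoyl)cycloheptan-1-one
Product: 12 (1R,4R,5R,6S)-6-[dimethyl(phenyl)silyl]-4-hydroxy-14-nordaucane-2,10-dione (cis-fused; 1-Me/H5/iPr/Si on the α face; 4-OH β), via lithium enolate 11 (not isolated)
Conditions: LiHMDS (1.05 equiv), THF, −78 → −40 °C; AcOH quench at −78 °C
Reagents that add atoms: lithium hexamethyldisilazide, [Li]N([Si](C)(C)C)[Si](C)(C)C (lithium only in 11)
Why: Kinetic deprotonation of the acetyl methyl group and an intramolecular aldol addition to the isopropyl ketone close the cis-fused cyclopentane, with the isopropyl group taking the open α face next to H5 so that the C4 hydroxyl is β, while one equivalent of a non-nucleophilic base at low temperature avoids retro-Claisen cleavage and dehydration.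

Step 6
Reactants: 12 (1R,4R,5R,6S)-6-[dimethyl(phenyl)silyl]-4-hydroxy-14-nordaucane-2,10-dione
Product: 13 (1S,4R,5R,6S)-6-[dimethyl(phenyl)silyl]-4-hydroxy-14-nordauc-8-ene-2,10-dione
Conditions: IBX (1.3 equiv), 4-methoxypyridine N-oxide (1.3 equiv), DMSO, 25 °C
Reagents that add atoms: none
Why: In this IBX dehydrogenation only the C10 ketone has both an α- and a β-hydrogen (C1 is quaternary and C4 next to C3 carries no hydrogen), so a single enone can form.

Step 7
Reactants: 13 (1S,4R,5R,6S)-6-[dimethyl(phenyl)silyl]-4-hydroxy-14-nordauc-8-ene-2,10-dione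
Product: 15 (1S,4R,5R,6S)-6-[dimethyl(phenyl)silyl]-4-hydroxydauc-8-ene-2,10-dione, via trimethylsilyl enol ether 14 (not isolated)
Conditions: Me2CuLi (2.5 equiv), TMSCl, THF, −78 °C; crude 14, Pd(OAc)2 (10 mol %), O2 (1 atm), DMSO, 25 °C; 0.5 M HCl, THF, 0 °C
Reagents that add atoms: lithium dimethylcuprate, [Li+].C[Cu-]C; chlorotrimethylsilane, C[Si](C)(C)Cl (atoms only in 14)
Why: Gilman conjugate addition trapped as the silyl enol ether, followed by Saegusa–Ito oxidation, puts the C14 methyl group on C8 and restores the C8=C9 double bond, so the transient C8 centre is erased.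

Step 8
Reactants: 15 (1S,4R,5R,6S)-6-[dimethyl(phenyl)silyl]-4-hydroxydauc-8-ene-2,10-dione
Product: 16 (1R,4R,5R,6S,10S)-6-[dimethyl(phenyl)silyl]-4,10-dihydroxydauc-8-en-2-one (10-OH β)
Conditions: NaBH4 (1.0 equiv), CeCl3·7H2O, MeOH, −78 °C
Reagents that add atoms: none
Why: Luche reduction prefers the conjugated ketone over the saturated, hindered C2 cyclopentanone, and hydride attacks C10 anti to the C1–C2 acyl bond (polar Felkin–Anh model, same face in the cerium chelate model), that is from the α face, to give the 10β-alcohol.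

Step 9
Reactants: 16 (1R,4R,5R,6S,10S)-6-[dimethyl(phenyl)silyl]-4,10-dihydroxydauc-8-en-2-one
Product: 17 (1R,4R,5R,6S,8S,9R,10R)-6-[dimethyl(phenyl)silyl]-8,9-epoxy-4,10-dihydroxydaucan-2-one (epoxide β)
Conditions: VO(acac)2 (3 mol %), t-BuOOH (1.3 equiv), CH2Cl2, 0 °C
Reagents that add atoms: tert-butyl hydroperoxide, CC(C)(C)OO
Why: Hydroxyl-directed vanadium epoxidation of the allylic alcohol delivers oxygen to the face of the C10 hydroxyl and sets C8 and C9 (syn epoxy alcohol), and no second secondary hydroxyl competes because C6 is still a silane.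

Step 10
Reactants: 17 (1R,4R,5R,6S,8S,9R,10R)-6-[dimethyl(phenyl)silyl]-8,9-epoxy-4,10-dihydroxydaucan-2-one
Product: 18 (1R,4R,5S,6S,8S,9R,10R)-8,9-epoxy-4,6,10-trihydroxydaucan-2-one
Conditions: Hg(OAc)2 (1.5 equiv), AcOOH (32 % in AcOH), NaOAc, 15 °C
Reagents that add atoms: peracetic acid, CC(=O)OO
Why: Fleming–Tamao oxidation (mercuridesilylation of the phenyl group, then peracid-induced carbon shift from silicon to oxygen) replaces silicon by hydroxyl with retention at C6, in the same buffered peracid medium in which epoxides are routinely prepared.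

Step 11
Reactants: 18 (1R,4R,5S,6S,8S,9R,10R)-8,9-epoxy-4,6,10-trihydroxydaucan-2-one; 19 angelic acid [(Z)-2-methylbut-2-enoic acid]
Product: 21 (1R,4R,5S,6S,8S,9R,10R)-6,10-bis(angeloyloxy)-8,9-epoxy-4-hydroxydaucan-2-one, via mixed anhydride 20 (not isolated)
Conditions: 19 (5 equiv), 2,4,6-trichlorobenzoyl chloride (5 equiv), Et3N, toluene, rt; then 18, 80 °C
Reagents that add atoms: 2,4,6-trichlorobenzoyl chloride, O=C(Cl)c1c(Cl)cc(Cl)cc1Cl (atoms only in 20)
Why: Yamaguchi-type esterification through the mixed anhydride, run without a nucleophilic catalyst, acylates both secondary alcohols, leaves the tertiary C4 hydroxyl free and keeps the Z geometry of the angelate.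

Step 12
Reactants: 21 (1R,4R,5S,6S,8S,9R,10R)-6,10-bis(angeloyloxy)-8,9-epoxy-4-hydroxydaucan-2-one
Product: 22 (1S,2S,4R,5S,6S,8S,9R,10R)-6,10-bis(angeloyloxy)-8,9-epoxydaucane-2,4-diol (CNP0265715.3)
Conditions: Me4NBH(OAc)3 (5 equiv), MeCN/AcOH 1:1, −30 °C
Reagents that add atoms: none
Why: In this Evans–Saksena reduction the 4β-hydroxyl binds the triacetoxyborohydride and delivers hydride to the β face of the C2 ketone, giving the 2α-alcohol (1,3-anti diol), while the esters and the epoxide are inert.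

**Compound list**
1 | cyclohex-2-en-1-one | O=C1C=CCCC1 | starting material
2 | 2-methylpropanal | CC(C)C=O | starting material
3 | pinacolboron enolate of (S)-3-[dimethyl(phenyl)silyl]cyclohexanone | C[Si](C)(c2ccccc2)[C@H]1CCCC(OB3OC(C)(C)C(C)(C)O3)=C1 | intermediate
4 | (2S,3S)-3-[dimethyl(phenyl)silyl]-2-(1-hydroxy-2-methylpropyl)cyclohexan-1-one | C[Si](C)(c2ccccc2)[C@H]1CCCC(=O)[C@@H]1C(O)C(C)C | intermediate
5 | 1-bromobut-2-yne | CC#CCBr | starting material
6 | but-2-ynylzinc bromide | CC#CC[Zn]Br | intermediate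
7 | (1S,2S,3S)-1-(buta-2,3-dien-2-yl)-3-[dimethyl(phenyl)silyl]-2-(1-hydroxy-2-methylpropyl)cyclohexan-1-ol | C[Si](C)(c2ccccc2)[C@H]1CCC[C@@](O)(C(C)=C=C)[C@@H]1C(O)C(C)C | intermediate
8 | 1-{(1R,2S,6S)-2-(buta-2,3-dien-2-yl)-6-[dimethyl(phenyl)silyl]-2-hydroxycyclohexyl}-2-methylpropan-1-one | C[Si](C)(c2ccccc2)[C@H]1CCC[C@@](O)(C(C)=C=C)[C@@H]1C(=O)C(C)C | intermediate
9 | allene oxide of 8 (2-methyl-3-methylideneoxiran-2-yl group on C10, oxygen syn to the C10 hydroxyl) | C[Si](C)(c2ccccc2)[C@H]1CCC[C@@](O)([C@]3(C)OC3=C)[C@@H]1C(=O)C(C)C | intermediate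
10 | (2S,3R,4S)-2-acetyl-4-[dimethyl(phenyl)silyl]-2-methyl-3-(2-methylpropanoyl)cycloheptan-1-one | C[Si](C)(c3ccccc3)[C@H]1CCCC(=O)[C@@](C(C)=O)(C)[C@@H]1C(=O)C(C)C | intermediate
11 | lithium enolate of the acetyl group of 10 | C[Si](C)(c3ccccc3)[C@H]1CCCC(=O)[C@@](C(=C)O[Li])(C)[C@@H]1C(=O)C(C)C | intermediate
12 | (1R,4R,5R,6S)-6-[dimethyl(phenyl)silyl]-4-hydroxy-14-nordaucane-2,10-dione | C[Si](C)(c3ccccc3)[C@H]1CCCC(=O)[C@@]2(C)[C@@H]1[C@](O)(C(C)C)CC2=O | intermediate
13 | (1S,4R,5R,6S)-6-[dimethyl(phenyl)silyl]-4-hydroxy-14-nordauc-8-ene-2,10-dione | C[Si](C)(c3ccccc3)[C@H]1CC=CC(=O)[C@@]2(C)[C@@H]1[C@](O)(C(C)C)CC2=O | intermediate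
14 | 10-(trimethylsilyloxy)-9-ene from methyl addition to 13 (C8 undefined) | C[Si](C)(c3ccccc3)[C@H]1CC(C)C=C(O[Si](C)(C)C)[C@@]2(C)[C@@H]1[C@](O)(C(C)C)CC2=O | intermediate
15 | (1S,4R,5R,6S)-6-[dimethyl(phenyl)silyl]-4-hydroxydauc-8-ene-2,10-dione | C[Si](C)(c3ccccc3)[C@H]1CC(C)=CC(=O)[C@@]2(C)[C@@H]1[C@](O)(C(C)C)CC2=O | intermediate
16 | (1R,4R,5R,6S,10S)-6-[dimethyl(phenyl)silyl]-4,10-dihydroxydauc-8-en-2-one | C[Si](C)(c3ccccc3)[C@H]1CC(C)=C[C@H](O)[C@@]2(C)[C@@H]1[C@](O)(C(C)C)CC2=O | intermediate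
17 | (1R,4R,5R,6S,8S,9R,10R)-6-[dimethyl(phenyl)silyl]-8,9-epoxy-4,10-dihydroxydaucan-2-one | C[Si](C)(c3ccccc3)[C@H]1C[C@]2(C)O[C@@H]2[C@H](O)[C@@]2(C)[C@@H]1[C@](O)(C(C)C)CC2=O | intermediate
18 | (1R,4R,5S,6S,8S,9R,10R)-8,9-epoxy-4,6,10-trihydroxydaucan-2-one | O[C@H]1C[C@]2(C)O[C@@H]2[C@H](O)[C@@]2(C)[C@@H]1[C@](O)(C(C)C)CC2=O | intermediate
19 | angelic acid | C/C=C(/C)C(=O)O | starting material
20 | angelic 2,4,6-trichlorobenzoic anhydride | C/C=C(/C)C(=O)OC(=O)c1c(Cl)cc(Cl)cc1Cl | intermediate
21 | (1R,4R,5S,6S,8S,9R,10R)-6,10-bis(angeloyloxy)-8,9-epoxy-4-hydroxydaucan-2-one | C/C=C(/C)C(=O)O[C@H]1C[C@]2(C)O[C@@H]2[C@H](OC(=O)/C(C)=C\C)[C@@]2(C)[C@@H]1[C@](O)(C(C)C)CC2=O | intermediate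
22 | (1S,2S,4R,5S,6S,8S,9R,10R)-6,10-bis(angeloyloxy)-8,9-epoxydaucane-2,4-diol | C/C=C(/C)C(=O)O[C@H]1C[C@]2(C)O[C@@H]2[C@H](OC(=O)/C(C)=C\C)[C@@]2(C)[C@@H]1[C@](O)(C(C)C)C[C@@H]2O | target

**Total step count:** 12. **Longest linear sequence:** 12.

**Steps most likely to fail**

1. **Step 4 (proposed new ring expansion).** The risks are a second epoxidation to the spirodiepoxide, migration of C9 instead of C5, and retro-aldol opening of the β-hydroxy ketone.
 - The fallback uses known chemistry. It sets out from 4 and comes back at 10, bypassing steps 2 to 4.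
 - (E)-But-2-en-2-yllithium/CeCl3 adds to 4 from the equatorial side and gives the tertiary allylic alcohol F1.
 - VO(acac)2/t-BuOOH gives the syn epoxy diol F2.
 - ZnBr2 in CH2Cl2 brings about the established 2,3-epoxy alcohol semipinacol ring expansion to the β-hydroxy cycloheptanone F3.
 - Dess–Martin periodinane (2.5 equiv) oxidises both secondary carbinols of F3 to 10.

2. **Step 5 (base aldol on a non-enolisable 1,3-diketone).** The risks are retro-Claisen cleavage by the new tertiary alkoxide, dehydration to the cyclopentenone, and enolisation at C9.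
 - The fallback sets out from 10 and comes back at 12.
 - LDA with TMSCl as internal quench at −78 °C gives the acetyl-derived silyl enol ether F4.
 - TiCl4 in CH2Cl2 at −78 °C closes F4 onto the isopropyl ketone (intramolecular Mukaiyama aldol), so no free alkoxide is ever present.
 - Aqueous work-up gives 12.

3. **Step 11 (double angeloylation).** The risks are the neopentyl-type 10β-hydroxyl next to the epoxide and Z-to-E drift to tiglate at 80 °C.
 - The fallback sets out from 18 and comes back at 21.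
 - DCC/DMAP coupling with 2-[bis(2,2,2-trifluoroethoxy)phosphoryl]propanoic acid gives the bis(phosphonopropanoate) F5.
 - A double Still–Gennari olefination (KHMDS, 18-crown-6, acetaldehyde, THF, −78 °C) builds both Z-configured 2-methylbut-2-enoates on the esters already in place and gives 21.

**Further compounds**
F1 | step 4 | (1S,2S,3S)-1-[(E)-but-2-en-2-yl]-3-[dimethyl(phenyl)silyl]-2-(1-hydroxy-2-methylpropyl)cyclohexan-1-ol | C[Si](C)(c2ccccc2)[C@H]1CCC[C@@](O)(/C(C)=C/C)[C@@H]1C(O)C(C)C
F2 | step 4 | syn epoxy diol of F1 (2,3-dimethyloxiran-2-yl group on C10, oxygen syn to the C10 hydroxyl) | C[Si](C)(c2ccccc2)[C@H]1CCC[C@@](O)([C@]3(C)O[C@H]3C)[C@@H]1C(O)C(C)C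
F3 | step 4 | 4-[dimethyl(phenyl)silyl]-2-(1-hydroxyethyl)-3-(1-hydroxy-2-methylpropyl)-2-methylcycloheptan-1-one (ring centres as in 10) | C[Si](C)(c3ccccc3)[C@H]1CCCC(=O)[C@@]([C@H](C)O)(C)[C@@H]1C(O)C(C)C
F4 | step 5 | trimethylsilyl enol ether of the acetyl group of 10 | C[Si](C)(c3ccccc3)[C@H]1CCCC(=O)[C@@](C(=C)O[Si](C)(C)C)(C)[C@@H]1C(=O)C(C)C
F5 | step 11 | 6,10-bis{2-[bis(2,2,2-trifluoroethoxy)phosphoryl]propanoate} of 18 | CC(P(=O)(OCC(F)(F)F)OCC(F)(F)F)C(=O)O[C@H]1C[C@]2(C)O[C@@H]2[C@H](OC(=O)C(C)P(=O)(OCC(F)(F)F)OCC(F)(F)F)[C@@]2(C)[C@@H]1[C@](O)(C(C)C)CC2=O
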